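The flavonol core is cut at its C4 carbonyl. C4 sits between the ring A carbon C4a and C3, and C4a is flanked by two equivalent oxygenated carbons (C5 and C8a), so C4 can be delivered as carbon monoxide between a symmetric ring A iodide and a ring B alkyne. One PdCl2(PPh3)2/CuI-catalysed three-component coupling forms C4–C4a and C3–C4 and assembles the whole C6–C3–C6 skeleton as an alkynone from three commercial precursors: 2-iodo-1,3,5-trimethoxybenzene, 4-ethynylanisole and carbon monoxide. Iodocyclisation then closes ring C and marks C3, iodine–magnesium exchange followed by borate oxidation installs O3, and global demethylation and chelation-controlled sulfation finish the route.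

Key step: step 1

Remark: flavone numbering is used (O1, C2, C3, C4, C4a, C5 to C8, C8a; ring B positions primed); the target has no stereocentre; it is drawn as the tris(hydrogen sulfate), and since aryl hydrogen sulfates are handled as salts, the last product is to be isolated as its tripotassium salt and is written in the neutral form of the given SMILES.

Step 1
Reactants: 1 2-iodo-1,3,5-trimethoxybenzene; 2 4-ethynylanisole; 3 carbon monoxide
Product: 4 3-(4-methoxyphenyl)-1-(2,4,6-trimethoxyphenyl)prop-2-yn-1-one
Conditions: PdCl2(PPh3)2 (5 mol%), CuI (2 mol%), Et3N (3 equiv), THF, CO (5 bar), 40 °C, slow addition of 2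
Reagents that add atoms: none
Why: Zerovalent palladium, formed in the flask from PdCl2(PPh3)2, inserts into the C–I bond of 1, carbon monoxide undergoes migratory insertion to give the aroyl complex ArC(O)PdI(PPh3)2, the copper acetylide formed from 2 and CuI transmetalates, and reductive elimination forms C3–C4, so that C4–C4a and C3–C4 arise in one catalytic cycle. The closest known reaction type is the carbonylative Sonogashira coupling of aryl iodides with terminal alkynes under CO. No ring is closed and no stereocentre is formed. The selectivity needed is acyl coupling over direct alkynylation: the two ortho methoxy groups hinder transmetalation at the arylpalladium stage and the electron-rich aryl group migrates readily to CO, which CO pressure and slow addition of 2 should reinforce. The mirror-symmetric substitution of 1 removes any regiochemical question on ring A, and the tertiary amine base cannot add to the ynone in conjugate fashion.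

Step 2
Reactants: 4 3-(4-methoxyphenyl)-1-(2,4,6-trimethoxyphenyl)prop-2-yn-1-one
Product: 5 3-iodo-5,7-dimethoxy-2-(4-methoxyphenyl)-4H-chromen-4-one
Conditions: ICl (1.1 equiv), CH2Cl2, −78 °C; Na2S2O3 quench
Reagents that add atoms: iodine monochloride, ClI
Why: Larock-type electrophilic iodocyclisation, in which ICl activates the alkyne, one of the two equivalent ortho methoxy oxygens attacks the anisyl-bearing alkyne carbon in 6-endo-dig mode and chloride removes the methyl group from the resulting oxonium ion, should close ring C with iodine at C3, while low temperature and near-stoichiometric ICl keep iodination of ring A in check.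

Step 3
Reactants: 5 3-iodo-5,7-dimethoxy-2-(4-methoxyphenyl)-4H-chromen-4-one
Product: 8 3-hydroxy-5,7-dimethoxy-2-(4-methoxyphenyl)-4H-chromen-4-one, via 3-chloromagnesioflavone 6 (not isolated), via flavon-3-yl dimethyl boronate 7 (not isolated)
Conditions: iPrMgCl·LiCl (1.1 equiv), THF, −40 °C; B(OMe)3, −40 to 0 °C; AcOOH, AcOH, 0 °C to rt; Na2S2O3 quench
Reagents that add atoms: peracetic acid, CC(=O)OO
Why: Iodine–magnesium exchange with iPrMgCl·LiCl is fast at low temperature on an sp2 C–I bond alpha to a vinylogous ester carbonyl, the 3-magnesiated flavone is trapped by trimethyl borate, and peracid oxidation of the C–B bond (1,2-shift of C3 from boron to oxygen) should give the flavonol, a sequence that parallels the known borate–peracid hydroxylation of 3-metalated flavones.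

Step 4
Reactants: 8 3-hydroxy-5,7-dimethoxy-2-(4-methoxyphenyl)-4H-chromen-4-one
Product: 9 kaempferol (3,5,7-trihydroxy-2-(4-hydroxyphenyl)-4H-chromen-4-one)
Conditions: BBr3 (8 equiv), CH2Cl2, −78 °C to rt; then MeOH, H2O
Reagents that add atoms: none
Why: BBr3 ether cleavage, in which the Lewis acid coordinates each aryl methyl ether (the 5-methoxy group first, assisted by the C4 carbonyl), bromide removes the methyl groups by SN2 and hydrolysis of the aryl borates releases the phenols, is well established for polymethoxyflavonols and should leave the pyranone untouched.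

Step 5
Reactants: 9 kaempferol
Product: 10 kaempferol 3,7,4'-tri-O-sulfate (target; isolated as the tripotassium salt)
Conditions: SO3·NMe3 (4.5 equiv), Et3N, DMF, 60 °C; then K+-form cation-exchange resin, H2O
Reagents that add atoms: sulfur trioxide–trimethylamine complex, C[N+](C)(C)S(=O)(=O)[O-]
Why: O-Sulfation of phenols with a sulfur trioxide–amine complex should esterify the 7-, 4'- and 3-hydroxyls, while the 5-hydroxyl, locked in a strong hydrogen bond to the C4 carbonyl and the least nucleophilic of the four, should stay free when the reagent is limited to a small excess over three equivalents and the temperature is kept moderate.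

Compound list
1 | 2-iodo-1,3,5-trimethoxybenzene | COc1cc(OC)c(I)c(OC)c1 | starting material
2 | 4-ethynylanisole (1-ethynyl-4-methoxybenzene) | C#Cc1ccc(OC)cc1 | starting material
3 | carbon monoxide | [C-]#[O+] | starting material
4 | 3-(4-methoxyphenyl)-1-(2,4,6-trimethoxyphenyl)prop-2-yn-1-one | COc1ccc(cc1)C#CC(=O)c1c(OC)cc(OC)cc1OC | intermediate
5 | 3-iodo-5,7-dimethoxy-2-(4-methoxyphenyl)-4H-chromen-4-one | COc1ccc(cc1)-c1oc2cc(OC)cc(OC)c2c(=O)c1I | intermediate
6 | 3-(chloromagnesio)-5,7-dimethoxy-2-(4-methoxyphenyl)-4H-chromen-4-one (LiCl complex, not isolated) | COc1ccc(cc1)-c1oc2cc(OC)cc(OC)c2c(=O)c1[Mg]Cl | intermediate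
7 | dimethyl [5,7-dimethoxy-2-(4-methoxyphenyl)-4-oxo-4H-chromen-3-yl]boronate (not isolated) | COc1ccc(cc1)-c1oc2cc(OC)cc(OC)c2c(=O)c1B(OC)OC | intermediate
8 | 3-hydroxy-5,7-dimethoxy-2-(4-methoxyphenyl)-4H-chromen-4-one (kaempferol 5,7,4'-trimethyl ether) | COc1ccc(cc1)-c1oc2cc(OC)cc(OC)c2c(=O)c1O | intermediate
9 | kaempferol | O=c1c(O)c(-c2ccc(O)cc2)oc2cc(O)cc(O)c12 | intermediate
10 | kaempferol 3,7,4'-tri-O-sulfate | O=c1c(OS(=O)(=O)O)c(-c2ccc(OS(=O)(=O)O)cc2)oc2cc(OS(=O)(=O)O)cc(O)c12 | target

Total step count: 5
Longest linear sequence: 5 steps (steps 1 to 5)

Steps most likely to fail, riskiest first: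

Step 3. The Grignard reagent may add to C2 or C4 of the pyranone in competition with the exchange, the 3-magnesiated flavone may be protonated before the borate captures it, or the C3 boronate may lose boron before oxidation; all three paths end in net loss of iodine without oxygenation. The fallback sets out from 5 and changes the polarity of the oxygenation. Hydrodeiodination with Pd(OAc)2, PPh3 and HCO2Na in DMF should give 5,7-dimethoxy-2-(4-methoxyphenyl)-4H-chromen-4-one F1, which is also the product of the protonation path and can be collected from a failed run. Dimethyldioxirane in acetone/CH2Cl2 at 0 °C should transfer oxygen to the C2=C3 enol ether bond to give racemic 2,3-epoxy-5,7-dimethoxy-2-(4-methoxyphenyl)chroman-4-one F2. Catalytic TsOH in CH2Cl2 should open the epoxide at C2 and, after loss of the C3 proton, deliver the flavonol, so the fallback comes back to the route at 8.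

Step 1. Oxidative addition into the electron-rich, doubly ortho-substituted C–I bond may be slow, the alkyne may couple directly without uptake of CO, or the alkyne may dimerise oxidatively. The fallback sets out from 2 and builds the same two bonds by polar chemistry. Deprotonation with nBuLi in THF at −78 °C gives lithium (4-methoxyphenyl)acetylide F3. Addition of F3 to commercial 2,4,6-trimethoxybenzaldehyde should give racemic 3-(4-methoxyphenyl)-1-(2,4,6-trimethoxyphenyl)prop-2-yn-1-ol F4, which is acid-sensitive and is best carried forward crude. Oxidation with MnO2 in CH2Cl2 at rt should give the ynone, so the fallback comes back to the route at 4.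

Step 5. Sulfation of the hindered, chelated 3-hydroxyl may stay incomplete, the 5-hydroxyl may be partly sulfated under forcing, and the 3-sulfate may be lost by acid-promoted hydrolysis during isolation, which would leave salt mixtures that are hard to separate. The fallback sets out from 9 and uses a protected sulfate. 2,2,2-Trichloroethyl chlorosulfate (3.3 equiv), Et3N and DMAP in THF at 0 °C should give the neutral kaempferol 3,7,4'-tris(2,2,2-trichloroethyl sulfate) F5, which can be purified on silica and separated from under- and over-sulfated esters. Zn dust and HCO2NH4 in MeOH at rt should remove the trichloroethyl groups by reductive fragmentation and release the trisulfate as its ammonium salt, so the fallback comes back to the route at 10.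

Further compounds
F1 | step 3 | 5,7-dimethoxy-2-(4-methoxyphenyl)-4H-chromen-4-one | COc1ccc(cc1)-c1cc(=O)c2c(OC)cc(OC)cc2o1
F2 | step 3 | 2,3-epoxy-5,7-dimethoxy-2-(4-methoxyphenyl)chroman-4-one (racemic, cis-fused; one enantiomer drawn) | COc1ccc(cc1)[C@@]12O[C@@H]1C(=O)c1c(OC)cc(OC)cc1O2
F3 | step 1 | lithium (4-methoxyphenyl)acetylide | [Li]C#Cc1ccc(OC)cc1
F4 | step 1 | 3-(4-methoxyphenyl)-1-(2,4,6-trimethoxyphenyl)prop-2-yn-1-ol (racemic) | COc1ccc(cc1)C#CC(O)c1c(OC)cc(OC)cc1OC
F5 | step 5 | kaempferol 3,7,4'-tris(2,2,2-trichloroethyl sulfate) | O=c1c(OS(=O)(=O)OCC(Cl)(Cl)Cl)c(-c2ccc(OS(=O)(=O)OCC(Cl)(Cl)Cl)cc2)oc2cc(OS(=O)(=O)OCC(Cl)(Cl)Cl)cc(O)c12
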